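All constants belong to no real substance; the run is a simulation.

A small charge of D sits in much more Z, and we follow how much of that D stays free.

Z 0.050 M; D 1.0 mM

    2 Z.D ⇌ Z.D2, settled at all times (K1 = 1.4 × 10⁵ L mol⁻¹)
    Z + D ⇌ Z.D (K2 = 6.6 L mol⁻¹, k2 = 0.0147 L mol⁻¹ s⁻¹)
    Z.D ⇌ D + E (K3 = 0.0463 M, k3 = 0.00806 s⁻¹)

- percentages count the Z that a species holds: one Z.D2 counts as two
- for a step with 2 of a species take k times the square, and two of it per event
- a form made of two catalysts counts as two
- charge of Z (flask): 0.050 M

1. the form that holds most of the catalyst when 10 % of the Z are converted (Z.D / Z.D2 / D)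
2. its share of the catalyst then
3. factor on the rate of making E when 10 % of the Z are converted if D is charged twice over
4. factor on the rate when 10 % of the Z are converted if D is charged at 0.20 mM instead

**Z entries.** At 10 % conversion c(Z) is 45.0 mM, so 5.00 mM of Z must stand in E, Z.D and Z.D2. The catalyst can hold at most 1.0 mM of it, so we first book c(E) at 4.00 mM.

**Level of Z.D.** Z.D goes on to E at 700 d⁻¹, faster than D takes up Z as charged at 64 d⁻¹, so we set its making equal to its loss (a steady state). From Z and from E it is made at 0.00136 s⁻¹ per D and lost at 0.0103 s⁻¹, so s = c(Z.D)/c(D) is 0.132.

**Pairing number.** We take the pairing step as balanced. P = 4.88, twice its constant times the square of s times the D charged, is the pairing number. With f the free share of the catalyst, the shares of D, Z.D and Z.D2 are f, s·f and P·f·f, and they add to one. This gives f = 35.1 %, Z.D 4.64 % and Z.D2 60.2 %, so we name Z.D2 as the largest form, though it stands outside the working round.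

**Books closed.** The catalyst then holds 0.649 mM of Z, which leaves c(E) at 4.35 mM, a little above our entry. With twice the D, s is 0.115, P is 7.41 and f is 30.0 %. With 0.20 mM, they are 0.146, 1.19 and 55.5 %. Taking the rate as Z.D going to E less D and E coming back, we commit to factors of 1.88 and 0.290.

**The forecast.** It names Z.D2 at 63 %, with factors 1.47 and 0.35, and holds that “free D and the rate grow roughly as the square root of the catalyst charge”. Its factors differ from ours.

**The run.** In this flask at 10 % conversion, Z.D2 holds 61.1 %, D 34.2 % and Z.D 4.67 %. The factors are 1.76 and 0.309, so doubling gives more than the forecast's range allows and less than our figure.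

**Short-lived Z.D.** At 4.00 d in this flask, Z.D has a half-life of 0.024 h by its forward step to D and E alone, shorter than the 0.35 h of D by its forward step to Z.D alone. When 10 % of the Z are converted in this flask, Z.D stands at 4.67 % of the catalyst against 34.2 % for D, a ratio of 0.137. In the flask charged with 0.20 mM the pairing number is 1.19, which puts Z.D2 at 36.7 % of the catalyst at 10 % conversion, and the run gives 36.8 % at the same conversion.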